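The constants used here are assumed; the flask was simulated.

A closed, stirred vessel held substrate and a little free acid, and I reckoned how far the substrate had gone by the end of the run.

    substrate + acid → weak acid + acid + product (k1 = 55.5 M⁻¹ s⁻¹)
    weak acid ⇌ conjugate base + acid, settled at all times (K2 = 3.2 × 10⁻⁵ M)
    substrate → weak acid + product (k3 = 0.0347 s⁻¹)
    substrate ⇌ dormant form (K4 = 1.54, k4 = 0.234 s⁻¹)
    weak acid → by-product carried off (k5 = 1.02 s⁻¹)

substrate 0.20 M; acid 6.00 mM; time 10 s

1. part of the substrate that has reacted at 10 s
2. pH of the solution at 10 s

- acid is the free proton; pH is minus the decimal logarithm of its molar concentration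
- what has gone from substrate into another species counts as reacted, even if it can come back
- run time (flask): 10 s

I froze the acid first. The acid-carried step hands it back, and even the whole charge standing as weak acid would, at balance, give 1.07 mM of conjugate base, less than the 6.00 mM of acid, so I took the pH as 2.22. Substrate then drained at a pseudo-first-order constant d, 0.368 s⁻¹, while it passed to the dormant form at 0.234 s⁻¹ and came back at b, 0.152 s⁻¹. The slow drain constant λ, the smaller root of the quadratic whose roots sum to d plus both exchange constants and multiply to d times b, came to 0.0834 s⁻¹; the larger root μ came to 0.670 s⁻¹. The slow term of the substrate's decay carried a weight (b − λ)/(μ − λ), 11.7 % of the charge when run back to the start, and with the fast term dropped I reckoned 94.9 % reacted.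

The forecast gave 94.9 % and pH 2.22, holding that the dormant form “acts as a reservoir that feeds substrate back slowly”.

The flask gave 94.9 % and pH 2.22, with acid at 100 % of its charge. The balance of weak acid with conjugate base made no difference to the part reacted. The method is constant acid, one quadratic and one exponential.

For the neighbour charged with 0.024 M of acid I reckoned d as 1.37 s⁻¹ and λ as 0.128 s⁻¹, which gave 0.445 % as substrate; that neighbour showed 0.45 %. The flask was not at rest at 10 s, holding 17.0 % as dormant form and 77.9 % as product. Carried on at λ, that dormant form reckoned out at 0.00935 % by 100 s, and the flask then held 0.00940 % of it, with product at >99.9 %.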